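**Plan**

- Retrosynthesis: the epoxide oxygen is removed last (E-C4=C5 alkene). The C5–C6 bond is then cut together with the lactone C12–O bond. C2–C3 (enolate alkylation), C10–C14 (methyl Grignard) and C8–C9 (aldol) lead back to a 2-silyl-3,4-disubstituted furan, 3,3-dimethoxybutan-2-one and an E-iodoallyl bromide.
- Enabling feature: C6 is the γ-carbon of the butenolide ring (O–C12(=O)–C11=C7–C6) and the direct neighbour of epoxide carbon C5. At the aldehyde level C6 is the free arm of a cis-4-oxo-2-enoate, the ring-chain tautomer of a 5-hydroxybutenolide that a furan ring (O, C6, C7, C11, C12) releases on photooxygenation. C5 is the sp2 carbon of an E-iodoalkene.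
- Forward: furan aldehyde (steps 1–3); C8–C9–C10–C1 by aldol and Grignard addition, then a temporary dioxasilinane ring (4–7); C2–C5 arm by alkylation (8–10); diacetate and unmasking of the furan (11–14); one chromium-mediated addition closes the ten-membered carbocycle and, by lactonization, the butenolide (15); desilylation and epoxidation (16–17).
- Stereochemistry: C8 from the chiral boron aldol; C10 from C8 by chelation-controlled methyl addition; C6 from C8 in the ring closure; C4 and C5 from C6 and the E geometry by allylic-strain-controlled epoxidation.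

Key step: step 15

Remark: germacranolide numbering is used (C1 ketone, C2/C3 methylenes, C4(C15 methyl)–C5 epoxide, C6 lactone carbinol, C7=C11, C8 and C10(C14 methyl) acetoxy carbons, C9 methylene, C12 lactone carbonyl, C13 hydroxymethyl), the SMILES is read as 4R,5R,6S,8S,10R with a trans epoxide, and Fur = 5-(tert-butyldimethylsilyl)-4-[(tert-butyldiphenylsilyloxy)methyl]furan-3-yl.

**Route**

Step 1
Reactants: 1 furan-3-ylmethanol
Product: 2 [2-(tert-butyldimethylsilyl)furan-3-yl]methanol
Conditions: n-BuLi (2.2 equiv), THF, −78 → 0 °C; TBSCl (1.1 equiv), 0 °C → rt; H2O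
Reagents that add atoms: tert-butyldimethylsilyl chloride CC(C)(C)[Si](C)(C)Cl
Why: Alkoxide-directed lithiation at the adjacent α-carbon followed by silylation (any O-silylated material should converge by retro-Brook 1,4 O-to-C silyl migration) should place silicon on the future C12, where it later directs the furan oxidation.

Step 2
Reactants: 2 [2-(tert-butyldimethylsilyl)furan-3-yl]methanol
Product: 3 5-(tert-butyldimethylsilyl)-4-(hydroxymethyl)furan-3-carbaldehyde
Conditions: n-BuLi (2.2 equiv), DME, 0 °C; DMF, −40 °C → rt; H2O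
Reagents that add atoms: N,N-dimethylformamide CN(C)C=O
Why: With the α-position next to the hydroxymethyl group blocked by the bulky silyl group, the lithium alkoxide should direct a second lithiation to the neighbouring β-carbon (directed ortho-metalation), and formylation installs the future C8 aldehyde.

Step 3
Reactants: 3 5-(tert-butyldimethylsilyl)-4-(hydroxymethyl)furan-3-carbaldehyde
Product: 4 5-(tert-butyldimethylsilyl)-4-[(tert-butyldiphenylsilyloxy)methyl]furan-3-carbaldehyde (Fur-CHO)
Conditions: TBDPSCl, imidazole, CH2Cl2, 0 °C → rt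
Reagents that add atoms: tert-butyldiphenylsilyl chloride CC(C)(C)[Si](Cl)(c1ccccc1)c1ccccc1
Why: Standard silylation of the primary alcohol (future C13 hydroxyl) with a group that should outlast the later acid step and the brief fluoride treatment at the diol.

Step 4
Reactants: 4 Fur-CHO; 5 3,3-dimethoxybutan-2-one
Product: 6 (1S)-1-Fur-1-hydroxy-4,4-dimethoxypentan-3-one
Conditions: 5, (+)-Ipc2BCl, Et3N, Et2O, 0 °C; then 4, −78 → −20 °C; H2O2, MeOH, pH 7 buffer
Reagents that add atoms: none
Why: Diisopinocampheylboron-mediated aldol of a methyl ketone that can enolize only at its methyl group (the other side is the ketal carbon); the chiral boron ligands should deliver the enolate to the Si face of the aldehyde through a cyclic transition state and set C8 as S.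

Step 5
Reactants: 6 (1S)-1-Fur-1-hydroxy-4,4-dimethoxypentan-3-one
Product: 7 (1S,3R)-1-Fur-4,4-dimethoxy-3-methylpentane-1,3-diol
Conditions: MeMgBr (3 equiv), THF/CH2Cl2, −78 °C; H2O
Reagents that add atoms: methylmagnesium bromide C[Mg]Br
Why: Chelation-controlled 1,3-induction in a Grignard addition: in the six-membered magnesium chelate of the C8 alkoxide and the C10 carbonyl the methyl group should add anti to the furyl substituent and set C10 as R.

Step 6
Reactants: 7 (1S,3R)-1-Fur-4,4-dimethoxy-3-methylpentane-1,3-diol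
Product: 8 (4R,6S)-2,2-di-tert-butyl-4-(1,1-dimethoxyethyl)-4-methyl-6-Fur-1,3,2-dioxasilinane
Conditions: tBu2Si(OTf)2, 2,6-lutidine, CH2Cl2, 0 °C
Reagents that add atoms: di-tert-butylsilyl bis(trifluoromethanesulfonate) CC(C)(C)[Si](OS(=O)(=O)C(F)(F)F)(OS(=O)(=O)C(F)(F)F)C(C)(C)C
Why: Silylene formation ties the secondary and the tertiary hydroxyl into one ring under non-acidic conditions, so that the C8 hydroxyl cannot close onto C1 when the ketal is opened and both oxygens survive the enolate chemistry.

Step 7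
Reactants: 8 (4R,6S)-2,2-di-tert-butyl-4-(1,1-dimethoxyethyl)-4-methyl-6-Fur-1,3,2-dioxasilinane
Product: 9 1-[(4R,6S)-2,2-di-tert-butyl-4-methyl-6-Fur-1,3,2-dioxasilinan-4-yl]ethan-1-one
Conditions: PPTS (cat.), acetone/H2O, 50 °C
Reagents that add atoms: water O
Why: Acid-catalysed hydrolysis of the acyclic dimethyl ketal, which should be more labile than the silylene and the silyl ethers, releases the C1 methyl ketone.

Step 8
Reactants: 10 prop-2-yn-1-ol
Product: 12 (E)-3-iodo-2-methylprop-2-en-1-ol, via alkenylalane 11 (not isolated)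
Conditions: AlMe3 (3 equiv), Cp2ZrCl2 (0.25 equiv), CH2Cl2, 0 °C → rt; I2, THF, −30 °C; aqueous work-up
Reagents that add atoms: trimethylaluminium C[Al](C)C; iodine II
Why: Negishi carboalumination adds methyl and aluminium syn across the alkyne with aluminium at the terminus, and iododealumination with retention should give the E-iodoalkene that becomes C4(C15)=C5.

Step 9
Reactants: 12 (E)-3-iodo-2-methylprop-2-en-1-ol
Product: 13 (E)-3-bromo-1-iodo-2-methylprop-1-ene
Conditions: CBr4, PPh3, CH2Cl2, 0 °C
Reagents that add atoms: carbon tetrabromide BrC(Br)(Br)Br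
Why: Appel bromination converts the primary allylic alcohol into the bromide without touching the alkenyl iodide.

Step 10
Reactants: 9 1-[(4R,6S)-2,2-di-tert-butyl-4-methyl-6-Fur-1,3,2-dioxasilinan-4-yl]ethan-1-one; 13 (E)-3-bromo-1-iodo-2-methylprop-1-ene
Product: 14 (E)-1-[(4R,6S)-2,2-di-tert-butyl-4-methyl-6-Fur-1,3,2-dioxasilinan-4-yl]-5-iodo-4-methylpent-4-en-1-one
Conditions: LDA (1.1 equiv), THF, −78 °C; then 13, DMPU, −78 → −30 °C
Reagents that add atoms: none
Why: Alkylation of the kinetic lithium enolate, which can form only at the C2 methyl group because C10 is quaternary, with a reactive allylic bromide should form the C2–C3 bond while the alkenyl iodide stays inert.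

Step 11
Reactants: 14 (E)-1-[(4R,6S)-2,2-di-tert-butyl-4-methyl-6-Fur-1,3,2-dioxasilinan-4-yl]-5-iodo-4-methylpent-4-en-1-one
Product: 15 (1S,3R,7E)-1-Fur-1,3-dihydroxy-8-iodo-3,7-dimethyloct-7-en-4-one
Conditions: HF·pyridine, pyridine, THF, 0 °C
Reagents that add atoms: none
Why: Fluoride should cleave the cyclic silylene much faster than the primary tert-butyldiphenylsilyl ether and leaves the carbon-bound silyl group on the furan untouched.

Step 12
Reactants: 15 (1S,3R,7E)-1-Fur-1,3-dihydroxy-8-iodo-3,7-dimethyloct-7-en-4-one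
Product: 16 (1S,3R,7E)-1-Fur-8-iodo-3,7-dimethyl-4-oxooct-7-ene-1,3-diyl diacetate
Conditions: Ac2O, DMAP, Et3N, CH2Cl2, rt → 40 °C
Reagents that add atoms: acetic anhydride CC(=O)OC(C)=O
Why: DMAP-catalysed acylation should acetylate the secondary C8 hydroxyl quickly and the tertiary C10 hydroxyl on warming, and doing it here removes the free C8 hydroxyl before it could form a transannular hemiketal with C1 in the macrocycle.

Step 13
Reactants: 16 (1S,3R,7E)-1-Fur-8-iodo-3,7-dimethyl-4-oxooct-7-ene-1,3-diyl diacetate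
Product: 19 (1S,3R,7E)-1-{4-[(tert-butyldiphenylsilyloxy)methyl]-2-hydroxy-5-oxo-2,5-dihydrofuran-3-yl}-8-iodo-3,7-dimethyl-4-oxooct-7-ene-1,3-diyl diacetate (both lactol epimers), via furan endoperoxide 17 (not isolated), via silyl oxoenoate 18 (not isolated)
Conditions: O2, tetraphenylporphyrin (cat.), visible light, CH2Cl2, −78 °C; then H2O, silica gel, rt
Reagents that add atoms: oxygen O=O
Why: Silyl-directed [4+2] photooxygenation of the furan: the endoperoxide fragments with migration of silicon from C12 to oxygen, so that C12 becomes the carboxyl carbon and C6 the aldehyde with full regiocontrol, and hydrolysis of the silyl ester gives the lactol, while the electron-poor iodoalkene should react far more slowly with singlet oxygen than the furan.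

Step 14
Reactants: 19 the γ-hydroxybutenolide from step 13
Product: 20 methyl (2Z,4S,6R,10E)-4,6-diacetoxy-2-[(tert-butyldiphenylsilyloxy)methyl]-3-formyl-11-iodo-6,10-dimethyl-7-oxoundeca-2,10-dienoate
Conditions: MeI, KHCO3, DMF, rt
Reagents that add atoms: iodomethane CI
Why: Under mild base the lactol opens to the aldehyde carboxylate (ring-chain tautomerism), so both lactol epimers converge on one compound, and O-alkylation of the carboxylate should give the normal methyl ester with the Z geometry fixed by the former ring.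

Step 15
Reactants: 20 methyl (2Z,4S,6R,10E)-4,6-diacetoxy-2-[(tert-butyldiphenylsilyloxy)methyl]-3-formyl-11-iodo-6,10-dimethyl-7-oxoundeca-2,10-dienoate
Product: 22 (4E,6R,8S,10R)-8,10-diacetoxy-13-(tert-butyldiphenylsilyloxy)-1-oxogermacra-4,7(11)-dien-12,6-olide, via hydroxy ester 21 (not isolated)
Conditions: CrCl2 (10 equiv), NiCl2 (1 mol % of CrCl2), degassed DMSO/THF, rt, slow addition of 20 (final 0.002 M); H2O work-up
Reagents that add atoms: none
Why: Zerovalent nickel formed in situ inserts into the C5–I bond, the alkenyl group passes to trivalent chromium with retention of the E geometry and adds to the chromium-bound aldehyde C6, and the resulting chromium alkoxide acylates itself on the cis methyl ester to give the butenolide. The closest known reaction type is the intramolecular Nozaki–Hiyama–Kishi macrocyclization, followed by the lactonization that normally follows additions to cis-4-oxo-2-enoates. The ten-membered carbocycle closes in a 10-exo-trig mode (carbonyl oxygen outside the new ring) and the lactone in a 5-exo-trig acyl substitution. The new stereocenter C6 is controlled by the C8 acetoxy center through the ring-forming transition state: C8–H eclipses the C7=C11 bond to avoid allylic strain with the C13 substituent, the aldehyde is held s-cis to the ester as in the lactol, and the chain should turn the corner at C7 to reach the Re face of the aldehyde, which gives 6R in the alkene (the arrangement of the target, where the same center is named S). The step needs aldehyde-over-ketone chemoselectivity and ring closure over oligomerization: the first is inherent to organochromium reagents and is reinforced by the E geometry, which points the C5–Cr bond away from C1 so that a five-membered closure onto the ketone is impossible, and the second is secured by slow addition at high dilution.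

Step 16
Reactants: 22 (4E,6R,8S,10R)-8,10-diacetoxy-13-(tert-butyldiphenylsilyloxy)-1-oxogermacra-4,7(11)-dien-12,6-olide
Product: 23 (4E,6R,8S,10R)-8,10-diacetoxy-13-hydroxy-1-oxogermacra-4,7(11)-dien-12,6-olide
Conditions: HF·pyridine, pyridine, THF, 0 °C → rt
Reagents that add atoms: none
Why: Fluoride-mediated cleavage of the primary silyl ether under buffered, non-basic conditions should spare the acetates and the base-sensitive butenolide.

Step 17
Reactants: 23 (4E,6R,8S,10R)-8,10-diacetoxy-13-hydroxy-1-oxogermacra-4,7(11)-dien-12,6-olide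
Product: 24 (4R,5R,6S,8S,10R)-8,10-diacetoxy-4,5-epoxy-13-hydroxy-1-oxogermacr-7(11)-en-12,6-olide (CNP0266633.2)
Conditions: mCPBA, NaHCO3, CH2Cl2, 0 °C
Reagents that add atoms: 3-chloroperbenzoic acid OOC(=O)c1cccc(Cl)c1
Why: Prilezhaev epoxidation of the only electron-rich alkene: allylic 1,3-strain with the C15 methyl group holds H6 in the alkene plane, the ring carbon C7 then shields one face, and the peracid should attack the exposed face syn to the lactone oxygen to give the trans 4R,5R epoxide (C6 is renamed S only because the CIP ranks of C5 and C7 swap).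

**Compound list**

1 | furan-3-ylmethanol | OCc1ccoc1 | starting material
2 | [2-(tert-butyldimethylsilyl)furan-3-yl]methanol | OCc1ccoc1[Si](C)(C)C(C)(C)C | intermediate
3 | 5-(tert-butyldimethylsilyl)-4-(hydroxymethyl)furan-3-carbaldehyde | O=Cc1coc([Si](C)(C)C(C)(C)C)c1CO | intermediate
4 | 5-(tert-butyldimethylsilyl)-4-[(tert-butyldiphenylsilyloxy)methyl]furan-3-carbaldehyde (Fur-CHO) | O=Cc1coc([Si](C)(C)C(C)(C)C)c1CO[Si](c1ccccc1)(c1ccccc1)C(C)(C)C | intermediate
5 | 3,3-dimethoxybutan-2-one | CC(=O)C(C)(OC)OC | starting material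
6 | (1S)-1-Fur-1-hydroxy-4,4-dimethoxypentan-3-one | CC(OC)(OC)C(=O)C[C@H](O)c1coc([Si](C)(C)C(C)(C)C)c1CO[Si](c1ccccc1)(c1ccccc1)C(C)(C)C | intermediate
7 | (1S,3R)-1-Fur-4,4-dimethoxy-3-methylpentane-1,3-diol | CC(OC)(OC)[C@](C)(O)C[C@H](O)c1coc([Si](C)(C)C(C)(C)C)c1CO[Si](c1ccccc1)(c1ccccc1)C(C)(C)C | intermediate
8 | (4R,6S)-2,2-di-tert-butyl-4-(1,1-dimethoxyethyl)-4-methyl-6-Fur-1,3,2-dioxasilinane | CC(OC)(OC)[C@@]1(C)C[C@@H](c2coc([Si](C)(C)C(C)(C)C)c2CO[Si](c2ccccc2)(c2ccccc2)C(C)(C)C)O[Si](C(C)(C)C)(C(C)(C)C)O1 | intermediate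
9 | 1-[(4R,6S)-2,2-di-tert-butyl-4-methyl-6-Fur-1,3,2-dioxasilinan-4-yl]ethan-1-one | CC(=O)[C@@]1(C)C[C@@H](c2coc([Si](C)(C)C(C)(C)C)c2CO[Si](c2ccccc2)(c2ccccc2)C(C)(C)C)O[Si](C(C)(C)C)(C(C)(C)C)O1 | intermediate
10 | prop-2-yn-1-ol | C#CCO | starting material
11 | dimethyl[(E)-3-(dimethylalumanyloxy)-2-methylprop-1-enyl]alumane (alkenylalane, not isolated) | C[Al](C)OC/C(C)=C/[Al](C)C | intermediate
12 | (E)-3-iodo-2-methylprop-2-en-1-ol | OC/C(C)=C/I | intermediate
13 | (E)-3-bromo-1-iodo-2-methylprop-1-ene | BrC/C(C)=C/I | intermediate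
14 | (E)-1-[(4R,6S)-2,2-di-tert-butyl-4-methyl-6-Fur-1,3,2-dioxasilinan-4-yl]-5-iodo-4-methylpent-4-en-1-one | I/C=C(\C)CCC(=O)[C@@]1(C)C[C@@H](c2coc([Si](C)(C)C(C)(C)C)c2CO[Si](c2ccccc2)(c2ccccc2)C(C)(C)C)O[Si](C(C)(C)C)(C(C)(C)C)O1 | intermediate
15 | (1S,3R,7E)-1-Fur-1,3-dihydroxy-8-iodo-3,7-dimethyloct-7-en-4-one | I/C=C(\C)CCC(=O)[C@](C)(O)C[C@H](O)c1coc([Si](C)(C)C(C)(C)C)c1CO[Si](c1ccccc1)(c1ccccc1)C(C)(C)C | intermediate
16 | (1S,3R,7E)-1-Fur-8-iodo-3,7-dimethyl-4-oxooct-7-ene-1,3-diyl diacetate | I/C=C(\C)CCC(=O)[C@](C)(OC(C)=O)C[C@H](OC(C)=O)c1coc([Si](C)(C)C(C)(C)C)c1CO[Si](c1ccccc1)(c1ccccc1)C(C)(C)C | intermediate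
17 | endoperoxide of 16 (2,3,7-trioxabicyclo[2.2.1]hept-5-ene across the two furan α-carbons, bridgehead epimers, not isolated) | I/C=C(\C)CCC(=O)[C@](C)(OC(C)=O)C[C@H](OC(C)=O)C1=C(CO[Si](c2ccccc2)(c2ccccc2)C(C)(C)C)C2([Si](C)(C)C(C)(C)C)OOC1O2 | intermediate
18 | tert-butyldimethylsilyl (2Z,4S,6R,10E)-4,6-diacetoxy-2-[(tert-butyldiphenylsilyloxy)methyl]-3-formyl-11-iodo-6,10-dimethyl-7-oxoundeca-2,10-dienoate (not isolated) | I/C=C(\C)CCC(=O)[C@](C)(OC(C)=O)C[C@H](OC(C)=O)/C(C=O)=C(\CO[Si](c1ccccc1)(c1ccccc1)C(C)(C)C)C(=O)O[Si](C)(C)C(C)(C)C | intermediate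
19 | (1S,3R,7E)-1-{4-[(tert-butyldiphenylsilyloxy)methyl]-2-hydroxy-5-oxo-2,5-dihydrofuran-3-yl}-8-iodo-3,7-dimethyl-4-oxooct-7-ene-1,3-diyl diacetate (lactol epimers) | I/C=C(\C)CCC(=O)[C@](C)(OC(C)=O)C[C@H](OC(C)=O)C1=C(CO[Si](c2ccccc2)(c2ccccc2)C(C)(C)C)C(=O)OC1O | intermediate
20 | methyl (2Z,4S,6R,10E)-4,6-diacetoxy-2-[(tert-butyldiphenylsilyloxy)methyl]-3-formyl-11-iodo-6,10-dimethyl-7-oxoundeca-2,10-dienoate | I/C=C(\C)CCC(=O)[C@](C)(OC(C)=O)C[C@H](OC(C)=O)/C(C=O)=C(\CO[Si](c1ccccc1)(c1ccccc1)C(C)(C)C)C(=O)OC | intermediate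
21 | methyl (4E,6R,8S,10R)-8,10-diacetoxy-13-(tert-butyldiphenylsilyloxy)-6-hydroxy-1-oxogermacra-4,7(11)-dien-12-oate, C6 and C12 cis on C7=C11 (formed as its chromium alkoxide, not isolated) | CC(=O)O[C@H]1C[C@@](C)(OC(C)=O)C(=O)CC/C(C)=C/[C@@H](O)/C1=C(/CO[Si](c2ccccc2)(c2ccccc2)C(C)(C)C)C(=O)OC | intermediate
22 | (4E,6R,8S,10R)-8,10-diacetoxy-13-(tert-butyldiphenylsilyloxy)-1-oxogermacra-4,7(11)-dien-12,6-olide | CC(=O)O[C@H]1C[C@@](C)(OC(C)=O)C(=O)CC/C(C)=C/[C@H]2OC(=O)C(CO[Si](c3ccccc3)(c3ccccc3)C(C)(C)C)=C12 | intermediate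
23 | (4E,6R,8S,10R)-8,10-diacetoxy-13-hydroxy-1-oxogermacra-4,7(11)-dien-12,6-olide | CC(=O)O[C@H]1C[C@@](C)(OC(C)=O)C(=O)CC/C(C)=C/[C@H]2OC(=O)C(CO)=C12 | intermediate
24 | (4R,5R,6S,8S,10R)-8,10-diacetoxy-4,5-epoxy-13-hydroxy-1-oxogermacr-7(11)-en-12,6-olide (CNP0266633.2) | CC(=O)O[C@H]1C[C@@](C)(OC(C)=O)C(=O)CC[C@@]2(C)O[C@@H]2[C@H]2OC(=O)C(CO)=C12 | target

**Count and risks**

Total step count: 17. Longest linear sequence: 15 steps (steps 1–7 and 10–17, from furan-3-ylmethanol); steps 8–9 make the side fragment 13.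

Steps most likely to fail:

1. Step 15. The alkenylchromium may add to the wrong face of the aldehyde (giving the 6-epimer), or chains may couple with one another instead of closing the ring. Fallback: close the ring one protecting-group stage earlier, with the dioxasilinane kept as a temporary ring that locks the C8–C9–C10 segment and so changes the conformational bias of the closing chain. If needed, a chiral oxazoline sulfonamide ligand on chromium can add reagent control. The fallback sets out from 14 and returns at 22. Photooxygenation of 14 under the conditions of step 13 should give the silylene-bridged lactol F1. Methylation with MeI and KHCO3 gives the silylene-bridged aldehyde ester F2. Ring closure with CrCl2 and catalytic NiCl2 at high dilution gives the silylene-bridged macrolactone F3. HF·pyridine then frees the macrocyclic diol F4, which is acetylated at once with Ac2O and DMAP, before the C8 hydroxyl settles as a hemiketal on C1, to give 22.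

2. Step 17. The peracid may be delivered to the wrong face of the C4=C5 alkene if the ring populates its other planar-chiral conformer. Fallback: a two-step bromohydrin route that places the oxygen on the face opposite to the one the electrophile attacks first. It sets out from 23 and returns at 24. NBS in aqueous DME should add bromine to the exposed face and water to C4 in an anti sense to give the bromohydrin F5. Ag2O in THF then closes the epoxide by attack of the C4 oxygen on C5 with inversion, giving 24.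

3. Step 4. The boron enolate may discriminate poorly between the two faces of the hindered furan aldehyde, which would lower the enantiomeric purity of every later compound. Fallback: set C8 by catalytic asymmetric conjugate borylation instead of by the aldol. It sets out from 4 and 5 and returns at 6. Claisen–Schmidt condensation (Ba(OH)2, EtOH) should give the E-enone F6. Copper-catalysed β-borylation (CuCl, NaOtBu, a chiral bisphosphine such as one enantiomer of a Josiphos ligand, B2pin2, MeOH, THF; ligand enantiomer chosen to give the S center) gives the β-boryl ketone F7. Oxidation with NaBO3 in THF/H2O replaces boron by hydroxyl with retention and gives 6.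

Further compounds
F1 | step 15 | (E)-1-[(4R,6S)-2,2-di-tert-butyl-6-{4-[(tert-butyldiphenylsilyloxy)methyl]-2-hydroxy-5-oxo-2,5-dihydrofuran-3-yl}-4-methyl-1,3,2-dioxasilinan-4-yl]-5-iodo-4-methylpent-4-en-1-one (lactol epimers) | I/C=C(\C)CCC(=O)[C@@]1(C)C[C@@H](C2=C(CO[Si](c3ccccc3)(c3ccccc3)C(C)(C)C)C(=O)OC2O)O[Si](C(C)(C)C)(C(C)(C)C)O1
F2 | step 15 | methyl (Z)-2-[(tert-butyldiphenylsilyloxy)methyl]-3-{(4S,6R)-2,2-di-tert-butyl-6-[(E)-5-iodo-4-methylpent-4-enoyl]-6-methyl-1,3,2-dioxasilinan-4-yl}-4-oxobut-2-enoate | I/C=C(\C)CCC(=O)[C@@]1(C)C[C@@H](/C(C=O)=C(\CO[Si](c2ccccc2)(c2ccccc2)C(C)(C)C)C(=O)OC)O[Si](C(C)(C)C)(C(C)(C)C)O1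
F3 | step 15 | (4E,6R,8S,10R)-13-(tert-butyldiphenylsilyloxy)-8,10-[(di-tert-butylsilanediyl)bis(oxy)]-1-oxogermacra-4,7(11)-dien-12,6-olide | CC(C)(C)[Si]1(C(C)(C)C)O[C@H]2C[C@@](C)(O1)C(=O)CC/C(C)=C/[C@H]3OC(=O)C(CO[Si](c4ccccc4)(c4ccccc4)C(C)(C)C)=C23
F4 | step 15 | (4E,6R,8S,10R)-13-(tert-butyldiphenylsilyloxy)-8,10-dihydroxy-1-oxogermacra-4,7(11)-dien-12,6-olide | O[C@H]1C[C@@](C)(O)C(=O)CC/C(C)=C/[C@H]2OC(=O)C(CO[Si](c3ccccc3)(c3ccccc3)C(C)(C)C)=C12
F5 | step 17 | (4R,5S,6S,8S,10R)-8,10-diacetoxy-5-bromo-4,13-dihydroxy-1-oxogermacr-7(11)-en-12,6-olide | CC(=O)O[C@H]1C[C@@](C)(OC(C)=O)C(=O)CC[C@@](C)(O)[C@@H](Br)[C@H]2OC(=O)C(CO)=C12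
F6 | step 4 | (E)-1-Fur-4,4-dimethoxypent-1-en-3-one | CC(OC)(OC)C(=O)/C=C/c1coc([Si](C)(C)C(C)(C)C)c1CO[Si](c1ccccc1)(c1ccccc1)C(C)(C)C
F7 | step 4 | (1S)-1-Fur-4,4-dimethoxy-1-(4,4,5,5-tetramethyl-1,3,2-dioxaborolan-2-yl)pentan-3-one | CC(OC)(OC)C(=O)C[C@H](B1OC(C)(C)C(C)(C)O1)c1coc([Si](C)(C)C(C)(C)C)c1CO[Si](c1ccccc1)(c1ccccc1)C(C)(C)C
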